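**Retrosynthetic overview**
- The side chain is cut at the CH2–C(sp2) bond: B-alkyl Suzuki–Miyaura coupling of a bicyclic 1-vinyl diene (after 9-BBN hydroboration) with a (Z)-2-iodo dienol that already carries the butenolide.
- The diene comes from the enol triflate of the trans-fused 2,5,5,8a-tetramethyldecal-1-one; this ketone has a single enolisable position, so the tetrasubstituted ring alkene is formed regiospecifically.
- Key step: ring B of that decalone is made by a one-carbon ring expansion of a trans-hydrindan-1-one (diazoethane insertion with 1,2-shift of the CH2 group), which inserts the methyl-bearing carbon next to the carbonyl.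
- The hydrindanone comes from 2-methylcyclopent-2-enone by enantioselective conjugate reverse-prenylation and anti enolate allylation (both stereocentres), then ring-closing metathesis and hydrogenation.
- Ring order: cyclopentanone (bought) → ring A (metathesis) → ring B (five to six by ring expansion); the butenolide is bought as 4-bromofuran-2(5H)-one and extended by Heck reaction, α-iodination and Luche reduction.

Assumption: ethereal diazoethane (freshly prepared from commercial N-ethyl-N-nitrosourea and KOH) is handled as a reagent; prenylmagnesium chloride solution and (2E)-penta-2,4-dienal are bought.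

**Step 1**
Reactants: 1 (3-methylbut-2-en-1-yl)magnesium chloride
Product: 2 trimethyl(3-methylbut-2-en-1-yl)silane
Conditions: Me3SiCl, THF, 0 °C → rt
Reagents that add atoms: chlorotrimethylsilane, C[Si](C)(C)Cl
Why: silylation of the allylic Grignard reagent occurs at the unhindered primary terminus and gives the prenylsilane needed for γ-selective Hosomi–Sakurai chemistry; no stereocentre is formed.

**Step 2**
Reactants: 3 2-methylcyclopent-2-en-1-one; 2 trimethyl(3-methylbut-2-en-1-yl)silane; 4 3-bromoprop-1-ene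
Product: 7 (2S,3S)-2-allyl-2-methyl-3-(2-methylbut-3-en-2-yl)cyclopentan-1-one, via silyl enol ether 5 (not isolated), via lithium enolate 6 (not isolated)
Conditions: chiral binaphthyl imidodiphosphorimidate acid (IDPi, N-triflyl, enantiomer giving (S)-5; 2 mol %), toluene, −60 °C; then MeLi, THF, 0 °C; then allyl bromide, DMPU, −78 → −20 °C
Reagents that add atoms: none
Why: Proposed new method: the IDPi acid is silylated by 2 and the silylium–IDPi ion pair activates enone 3 inside the chiral anion pocket, so 2 attacks the β-carbon through its γ-carbon (SE2′, giving the 1,1-dimethylallyl group and setting C3 as S) and silyl transfer to oxygen releases 5 and regenerates the silylium catalyst (closest known reactions: TiCl4-mediated Hosomi–Sakurai conjugate addition of prenylsilane to enones and IDPi-catalysed asymmetric Sakurai allylation of aldehydes and Mukaiyama–Michael additions); MeLi then frees the regiodefined enolate 6 (Stork), which is allylated anti to the bulky C3 group to set the quaternary C2 as S.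

**Step 3**
Reactants: 7 (2S,3S)-2-allyl-2-methyl-3-(2-methylbut-3-en-2-yl)cyclopentan-1-one
Product: 9 (3aS,7aS)-4,4,7a-trimethyloctahydro-1H-inden-1-one, via hexahydroindenone 8 (not isolated)
Conditions: second-generation Grubbs catalyst (5 mol %), ClCH2CH2Cl, 60 °C; then H2 (7 bar), 70 °C, same pot
Reagents that add atoms: none
Why: ring-closing metathesis of the trans-disposed allyl and 1,1-dimethylallyl arms (helped by the gem-dimethyl group; neither fusion centre can epimerise) closes ring A trans-fused, and the ruthenium hydride formed under H2 (tandem metathesis–hydrogenation) saturates the only C=C; no new stereocentre is formed.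

**Step 4**
Reactants: 9 (3aS,7aS)-4,4,7a-trimethyloctahydro-1H-inden-1-one
Product: 10 (4aS,8aS)-2,5,5,8a-tetramethyloctahydronaphthalen-1(2H)-one (C2 epimers)
Conditions: MeCHN2 (Et2O solution, 1.5 equiv), Sc(OTf)3 (10 mol %), CH2Cl2, −78 → −40 °C
Reagents that add atoms: diazoethane, CC=[N+]=[N-]
Why: Lewis-acid-catalysed diazoalkane–ketone homologation (Tiffeneau–Demjanov-type ring expansion): diazoethane adds to the activated carbonyl and the less substituted CH2 (not the quaternary carbon) undergoes the 1,2-shift with loss of N2, as in D-homoannulation of 17-ketosteroids, so ring B grows from five to six members with the methyl-bearing carbon next to C=O; C4a and C8a are untouched and the new C2 centre is made sp2 in step 5.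

**Step 5**
Reactants: 10 (4aS,8aS)-2,5,5,8a-tetramethyloctahydronaphthalen-1(2H)-one
Product: 12 (4aS,8aS)-2,5,5,8a-tetramethyl-3,4,4a,5,6,7,8,8a-octahydronaphthalen-1-yl trifluoromethanesulfonate, via potassium enolate 11 (not isolated)
Conditions: KN(SiMe3)2, THF, −78 → 0 °C; then PhNTf2, −78 °C → rt
Reagents that add atoms: N-phenylbis(trifluoromethanesulfonimide), O=S(=O)(N(c1ccccc1)S(=O)(=O)C(F)(F)F)C(F)(F)F
Why: C2–H is the only enolisable position (C8a is quaternary), so enolate O-triflation gives one regiodefined tetrasubstituted enol triflate, as for 2,2,6-trimethylcyclohexanone, and both C2 epimers converge.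

**Step 6**
Reactants: 12 (4aS,8aS)-2,5,5,8a-tetramethyl-3,4,4a,5,6,7,8,8a-octahydronaphthalen-1-yl trifluoromethanesulfonate; 13 potassium vinyltrifluoroborate
Product: 14 (4aS,8aS)-1-ethenyl-2,5,5,8a-tetramethyl-3,4,4a,5,6,7,8,8a-octahydronaphthalene
Conditions: PdCl2(dppf) (5 mol %), Cs2CO3, THF/H2O (10:1), 70 °C
Reagents that add atoms: none
Why: Suzuki–Miyaura coupling of an alkenyl triflate with a vinyltrifluoroborate; hindered 2,6,6-trisubstituted cyclohexenyl triflates are established partners and the ring alkene position is fixed by the triflate.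

**Step 7**
Reactants: 15 4-bromofuran-2(5H)-one; 16 (2E)-penta-2,4-dienal
Product: 17 (2E,4E)-5-(5-oxo-2,5-dihydrofuran-3-yl)penta-2,4-dienal
Conditions: Pd(OAc)2 (5 mol %), Bu4NCl, NaHCO3, DMF, 50 °C
Reagents that add atoms: none
Why: Mizoroki–Heck reaction (Jeffery conditions) of the β-bromo enoate at the terminal CH2 of the electron-poor diene; syn insertion and β-hydride elimination give the (E)-alkene.

**Step 8**
Reactants: 17 (2E,4E)-5-(5-oxo-2,5-dihydrofuran-3-yl)penta-2,4-dienal
Product: 18 (2Z,4E)-2-iodo-5-(5-oxo-2,5-dihydrofuran-3-yl)penta-2,4-dienal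
Conditions: I2, K2CO3, DMAP (20 mol %), THF/H2O (1:1), 0 °C → rt
Reagents that add atoms: iodine, [I][I]
Why: amine-catalysed α-iodination of an enal (Baylis–Hillman-type DMAP addition, iodination of the enolate, elimination); the aldehyde is far more electrophilic than the lactone, and elimination restores the isomer with CHO trans to the chain, which places iodine cis to C4 (2Z).

**Step 9**
Reactants: 18 (2Z,4E)-2-iodo-5-(5-oxo-2,5-dihydrofuran-3-yl)penta-2,4-dienal
Product: 19 (2Z,4E)-2-iodo-5-(5-oxo-2,5-dihydrofuran-3-yl)penta-2,4-dien-1-ol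
Conditions: NaBH4, CeCl3·7H2O, MeOH, −78 °C
Reagents that add atoms: none
Why: Luche 1,2-reduction of the aldehyde; the butenolide, the diene and the vinyl iodide are inert at −78 °C and the alkene geometries are untouched.

**Step 10**
Reactants: 14 (4aS,8aS)-1-ethenyl-2,5,5,8a-tetramethyl-3,4,4a,5,6,7,8,8a-octahydronaphthalene; 19 (2Z,4E)-2-iodo-5-(5-oxo-2,5-dihydrofuran-3-yl)penta-2,4-dien-1-ol
Product: 21 4-[(1E,3E)-4-(hydroxymethyl)-6-[(4aS,8aS)-2,5,5,8a-tetramethyl-3,4,4a,5,6,7,8,8a-octahydronaphthalen-1-yl]hexa-1,3-dien-1-yl]furan-2(5H)-one (CNP0232848.5), via alkylborane 20 (not isolated)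
Conditions: 9-BBN-H, THF, 0 °C → rt; then 19, PdCl2(dppf) (5 mol %), AsPh3 (5 mol %), Cs2CO3 (aq), DMF, rt
Reagents that add atoms: none
Why: 9-BBN adds anti-Markovnikov to the monosubstituted vinyl group only (the tetrasubstituted ring alkene is inert), and the B-alkyl Suzuki–Miyaura coupling with the vinyl iodide proceeds with retention, so the new CH2 group is cis to the dienyl chain and CH2OH trans to it (3E); the free OH and the butenolide tolerate mild aqueous base at rt.

**Compound list**
1 | (3-methylbut-2-en-1-yl)magnesium chloride (prenylmagnesium chloride, THF solution) | CC(C)=CC[Mg]Cl | starting material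
2 | trimethyl(3-methylbut-2-en-1-yl)silane | CC(C)=CC[Si](C)(C)C | intermediate
3 | 2-methylcyclopent-2-en-1-one | CC1=CCCC1=O | starting material
4 | 3-bromoprop-1-ene (allyl bromide) | C=CCBr | starting material
5 | (S)-trimethyl{[2-methyl-3-(2-methylbut-3-en-2-yl)cyclopent-1-en-1-yl]oxy}silane | C[Si](C)(C)OC1=C(C)[C@H](C(C)(C)C=C)CC1 | intermediate
6 | lithium (S)-2-methyl-3-(2-methylbut-3-en-2-yl)cyclopent-1-en-1-olate | [Li+].[O-]C1=C(C)[C@H](C(C)(C)C=C)CC1 | intermediate
7 | (2S,3S)-2-allyl-2-methyl-3-(2-methylbut-3-en-2-yl)cyclopentan-1-one | O=C1[C@@](C)(CC=C)[C@H](C(C)(C)C=C)CC1 | intermediate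
8 | (3aS,7aS)-4,4,7a-trimethyl-2,3,3a,4,7,7a-hexahydro-1H-inden-1-one | O=C1[C@@]2(C)CC=CC(C)(C)[C@@H]2CC1 | intermediate
9 | (3aS,7aS)-4,4,7a-trimethyloctahydro-1H-inden-1-one | O=C1[C@@]2(C)CCCC(C)(C)[C@@H]2CC1 | intermediate
10 | (4aS,8aS)-2,5,5,8a-tetramethyloctahydronaphthalen-1(2H)-one (C2 epimers) | CC1C(=O)[C@@]2(C)CCCC(C)(C)[C@@H]2CC1 | intermediate
11 | potassium (4aS,8aS)-2,5,5,8a-tetramethyl-3,4,4a,5,6,7,8,8a-octahydronaphthalen-1-olate | [K+].CC1=C([O-])[C@@]2(C)CCCC(C)(C)[C@@H]2CC1 | intermediate
12 | (4aS,8aS)-2,5,5,8a-tetramethyl-3,4,4a,5,6,7,8,8a-octahydronaphthalen-1-yl trifluoromethanesulfonate | CC1=C(OS(=O)(=O)C(F)(F)F)[C@@]2(C)CCCC(C)(C)[C@@H]2CC1 | intermediate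
13 | potassium vinyltrifluoroborate | [K+].C=C[B-](F)(F)F | starting material
14 | (4aS,8aS)-1-ethenyl-2,5,5,8a-tetramethyl-3,4,4a,5,6,7,8,8a-octahydronaphthalene | CC1=C(C=C)[C@@]2(C)CCCC(C)(C)[C@@H]2CC1 | intermediate
15 | 4-bromofuran-2(5H)-one | O=C1C=C(Br)CO1 | starting material
16 | (2E)-penta-2,4-dienal | C=C/C=C/C=O | starting material
17 | (2E,4E)-5-(5-oxo-2,5-dihydrofuran-3-yl)penta-2,4-dienal | O=C/C=C/C=C/C1=CC(=O)OC1 | intermediate
18 | (2Z,4E)-2-iodo-5-(5-oxo-2,5-dihydrofuran-3-yl)penta-2,4-dienal | I/C(C=O)=C\C=C\C1=CC(=O)OC1 | intermediate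
19 | (2Z,4E)-2-iodo-5-(5-oxo-2,5-dihydrofuran-3-yl)penta-2,4-dien-1-ol | I/C(CO)=C\C=C\C1=CC(=O)OC1 | intermediate
20 | 9-{2-[(4aS,8aS)-2,5,5,8a-tetramethyl-3,4,4a,5,6,7,8,8a-octahydronaphthalen-1-yl]ethyl}-9-borabicyclo[3.3.1]nonane | CC1=C(CCB3C4CCCC3CCC4)[C@@]2(C)CCCC(C)(C)[C@@H]2CC1 | intermediate
21 | 4-[(1E,3E)-4-(hydroxymethyl)-6-[(4aS,8aS)-2,5,5,8a-tetramethyl-3,4,4a,5,6,7,8,8a-octahydronaphthalen-1-yl]hexa-1,3-dien-1-yl]furan-2(5H)-one (CNP0232848.5) | CC1=C(CC/C(=C\C=C\C2=CC(=O)OC2)CO)[C@@]2(C)CCCC(C)(C)[C@@H]2CC1 | target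

**Totals and risks**
Total step count: 10 (one-pot sequences counted as one step). Longest linear sequence: 7 steps (steps 1–6 and 10); steps 7–9 make the side-chain fragment.

Step 2 (proposed new step) is the most likely to fail: the nucleophile must form a quaternary–tertiary bond at the β-carbon of an α-substituted enone inside a confined catalyst, so rate and ee are uncertain. The fallback uses known chemistry, sets out from 3, 2 and 4 and comes back at 7. The conjugate addition is run with achiral HNTf2 (which gives Me3SiNTf2 in situ, a known catalyst for Hosomi–Sakurai reactions) to give the racemic silyl enol ether F1. MeLi converts it into the racemic lithium enolate F2, and allyl bromide gives the racemic trans ketone F3. The enantiomers of F3 are then separated by preparative chromatography on a chiral phase, and the (2S,3S) enantiomer is 7.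

Step 4 is the second risk: diazoethane is volatile and hazardous, the neopentyl ketone is hindered, and epoxide formation or double insertion can compete. The fallback sets out from 9 and comes back at 10, and it keeps the one-carbon ring expansion but separates it from the methylation. Me3SiCHN2 with Sc(OTf)3 (a known catalytic single homologation, again with CH2 migration) gives the α-silyl ketone F4. Acidic work-up removes silicon to give (4aS,8aS)-5,5,8a-trimethyloctahydronaphthalen-1(2H)-one F5. LiN(iPr)2 forms the lithium enolate F6 at the only α-CH2, and MeI gives 10.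

Step 8 is the third risk: the α-iodination must discriminate between the enal and the butenolide, and DMAP could add 1,6 to the extended acceptor. The fallback sets out from 16 and 14 and comes back at 21; it moves the butenolide attachment to the end. Dienal 16 is iodinated under the same amine-catalysed conditions to (2Z)-2-iodopenta-2,4-dienal F7, and Luche reduction gives (2Z)-2-iodopenta-2,4-dien-1-ol F8. B-alkyl Suzuki–Miyaura coupling of F8 with alkylborane 20 (made from 14 as in step 10) gives (2E)-2-{2-[(4aS,8aS)-2,5,5,8a-tetramethyl-3,4,4a,5,6,7,8,8a-octahydronaphthalen-1-yl]ethyl}penta-2,4-dien-1-ol F9. A terminal Mizoroki–Heck reaction of F9 with 15 (Pd(OAc)2, Bu4NCl, NaHCO3, DMF) then gives 21.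

**Further compounds**
F1 | step 2 | racemic trimethyl{[2-methyl-3-(2-methylbut-3-en-2-yl)cyclopent-1-en-1-yl]oxy}silane | C[Si](C)(C)OC1=C(C)[C@H](C(C)(C)C=C)CC1.C[Si](C)(C)OC1=C(C)[C@@H](C(C)(C)C=C)CC1
F2 | step 2 | racemic lithium 2-methyl-3-(2-methylbut-3-en-2-yl)cyclopent-1-en-1-olate | [Li+].[O-]C1=C(C)[C@H](C(C)(C)C=C)CC1.[Li+].[O-]C1=C(C)[C@@H](C(C)(C)C=C)CC1
F3 | step 2 | racemic trans-2-allyl-2-methyl-3-(2-methylbut-3-en-2-yl)cyclopentan-1-one | O=C1[C@@](C)(CC=C)[C@H](C(C)(C)C=C)CC1.O=C1[C@](C)(CC=C)[C@@H](C(C)(C)C=C)CC1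
F4 | step 4 | (4aS,8aS)-5,5,8a-trimethyl-2-(trimethylsilyl)octahydronaphthalen-1(2H)-one | C[Si](C)(C)C1C(=O)[C@@]2(C)CCCC(C)(C)[C@@H]2CC1
F5 | step 4 | (4aS,8aS)-5,5,8a-trimethyloctahydronaphthalen-1(2H)-one | O=C1[C@@]2(C)CCCC(C)(C)[C@@H]2CCC1
F6 | step 4 | lithium (4aS,8aS)-5,5,8a-trimethyl-3,4,4a,5,6,7,8,8a-octahydronaphthalen-1-olate | [Li+].C1=C([O-])[C@@]2(C)CCCC(C)(C)[C@@H]2CC1
F7 | step 8 | (2Z)-2-iodopenta-2,4-dienal | I/C(C=O)=C\C=C
F8 | step 8 | (2Z)-2-iodopenta-2,4-dien-1-ol | I/C(CO)=C\C=C
F9 | step 8 | (2E)-2-{2-[(4aS,8aS)-2,5,5,8a-tetramethyl-3,4,4a,5,6,7,8,8a-octahydronaphthalen-1-yl]ethyl}penta-2,4-dien-1-ol | CC1=C(CC/C(=C\C=C)CO)[C@@]2(C)CCCC(C)(C)[C@@H]2CC1
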